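**Plan**

- Retrosynthesis: the C6–H bond of ring A is traced back to C6–NH2 (removal through a diazonium ion). Then all five C–Br bonds are cut at once (C3, C4, C5 on ring A; C2' and C4' on ring B). Last, the C6–N bond is cut (nitro group from nitration).
- The diaryl ether C–O bond is never cut; it is bought in 2-phenoxyphenol.
- Forward: no ring is built. 2-Phenoxyphenol is nitrated at C6, reduced, brominated five times in one flask and deaminated.
- Enabling feature: ring A of the target keeps a single hydrogen, at C6 beside the C1 hydroxyl. A nitrogen parked on C6 activates C5 (ortho) and C3 (para), the hydroxyl activates C4 (para), and the nitrogen is then exchanged for that hydrogen.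
- Stereochemistry: the target is achiral and has no stereocentre, so none has to be set.

Key step: step 3

Remark on numbering: in the discussion ring A carries the target locants (C1 OH, C2 aryloxy, C3–C5 Br, C6 H) and ring B carries primes; the systematic names of intermediates use their own locants.
Remark on salts: the ammonium salts that amines 3 and 7 form with acid in the flask are treated as the same numbered compounds; the free bases are released on work-up.

Step 1
Reactants: 1 2-phenoxyphenol
Product: 2 2-nitro-6-phenoxyphenol
Conditions: 65% HNO3 (1.0 equiv), AcOH, 10–15 °C; SiO2 chromatography to remove the para-nitro isomer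
Reagents that add atoms: nitric acid, O[N+](=O)[O-]
Why: Electrophilic aromatic nitration of a phenol: the hydroxyl, the strongest donor present, sends the nitronium ion to its one free ortho carbon (C6) and to C4, and the internally hydrogen-bonded ortho-nitrophenol 2 is much less polar than the para isomer, so it should separate cleanly on silica.

Step 2
Reactants: 2 2-nitro-6-phenoxyphenol
Product: 3 2-amino-6-phenoxyphenol
Conditions: H2 (1 atm), 10% Pd/C, MeOH, rt; filtered and concentrated under argon
Reagents that add atoms: none
Why: Catalytic hydrogenation of an aromatic nitro group to the aniline, which is safe here because no halogen is yet present and the diaryl ether is inert to H2 over Pd/C; the air-sensitive aminophenol is carried on at once.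

Step 3
Reactants: 3 2-amino-6-phenoxyphenol; 4 bromine
Product: 7 2-amino-3,4,5-tribromo-6-(2,4-dibromophenoxy)phenol, via ring A tribromide 5 (not isolated), via 4'-bromophenoxy tetrabromide 6 (not isolated)
Conditions: 33% HBr/AcOH (1.1 equiv), AcOH, 20 °C; Br2 (5.2 equiv) in AcOH dropwise, 20 °C then 50 °C; aq NaHSO3, then aq NaOAc
Reagents that add atoms: bromine, BrBr
Why: Each bromine enters by electrophilic aromatic substitution through an arenium ion, the amine reacting through the small share of free base in equilibrium with its hydrobromide. The closest known reaction type is the exhaustive bromination of anilines and phenols to their 2,4,6-tribromo derivatives, together with the para-then-ortho bromination of aryl ethers by Br2 in acetic acid. No ring closes and no stereocentre is formed. On ring A the hydroxyl activates C4 (para) and the amine activates C3 (para) and C5 (ortho), both reinforced by the ether oxygen, so ring A should fill completely to tribromide 5 and no positional isomer can arise there. The crowded C2–O bond is then twisted, which leaves the ether lone pair to ring B and sends bromine to C4' (tetrabromide 6) and next to C2', while C6' lies meta to two bromines and should resist the small excess of uncatalysed Br2. The control needed is therefore position and a stop at five bromines; the acidic medium limits oxidation of the aminophenol, and the bisulfite work-up returns N-bromo or bromocyclohexadienone species to 7.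

Step 4
Reactants: 7 2-amino-3,4,5-tribromo-6-(2,4-dibromophenoxy)phenol
Product: 9 3,4,5-tribromo-2-(2,4-dibromophenoxy)phenol, via arenediazonium hydrogen sulfate 8 (not isolated)
Conditions: NaNO2 in conc. H2SO4 (1.2 equiv), AcOH, 10–15 °C; then poured into 50% aq H3PO2 (10 equiv), Cu2O (5 mol%), 0–5 °C → rt
Reagents that add atoms: none
Why: Diazotization of a weakly basic polybromoaniline with nitrosylsulfuric acid followed by hypophosphorous acid hydrodediazoniation, a radical chain in which the aryl radical formed by loss of N2 takes hydrogen from H3PO2; the strong acid keeps the ortho-hydroxy diazonium ion 8 from resting as a diazo oxide, azo coupling is impossible because every ring A carbon is substituted, and the aryl bromides and the ether are untouched.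

**Compound list**

1 | 2-phenoxyphenol | Oc1ccccc1Oc1ccccc1 | starting material
2 | 2-nitro-6-phenoxyphenol | O=[N+]([O-])c1cccc(Oc2ccccc2)c1O | intermediate
3 | 2-amino-6-phenoxyphenol | Nc1cccc(Oc2ccccc2)c1O | intermediate
4 | bromine | BrBr | starting material
5 | 2-amino-3,4,5-tribromo-6-phenoxyphenol (ring A tribromide, formed and consumed in the flask of step 3) | Nc1c(Br)c(Br)c(Br)c(Oc2ccccc2)c1O | intermediate
6 | 2-amino-3,4,5-tribromo-6-(4-bromophenoxy)phenol (tetrabromide, formed and consumed in the flask of step 3) | Nc1c(Br)c(Br)c(Br)c(Oc2ccc(Br)cc2)c1O | intermediate
7 | 2-amino-3,4,5-tribromo-6-(2,4-dibromophenoxy)phenol | Nc1c(Br)c(Br)c(Br)c(Oc2ccc(Br)cc2Br)c1O | intermediate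
8 | 2,3,4-tribromo-5-(2,4-dibromophenoxy)-6-hydroxybenzenediazonium hydrogen sulfate (formed and consumed in the flask of step 4) | N#[N+]c1c(Br)c(Br)c(Br)c(Oc2ccc(Br)cc2Br)c1O.OS(=O)(=O)[O-] | intermediate
9 | 3,4,5-tribromo-2-(2,4-dibromophenoxy)phenol | Oc1cc(Br)c(Br)c(Br)c1Oc1ccc(Br)cc1Br | target

**Totals**

Total step count: 4. Longest linear sequence: 4 steps (1 → 2 → 3 → 7 → 9).

**Steps most likely to fail**

Step 3 (fivefold bromination). Bromine may act on the aminophenol as an oxidant (quinone imine formation and condensation) faster than as an electrophile. The ring B bromination may also stall after C4' or run on to C6'. The fallback sets out from nitrophenol 2 and splits the bromination around the reduction. Br2 (3.2 equiv) in AcOH at 60 °C should brominate C4 (para to the hydroxyl, meta to the nitro group) and C4' and C2' of ring B, while the nitro group shuts down C3 and C5; this should give 4-bromo-2-(2,4-dibromophenoxy)-6-nitrophenol F1. SnCl2·2H2O in EtOH at 70 °C, which spares aryl bromides, should reduce it to 2-amino-4-bromo-6-(2,4-dibromophenoxy)phenol F2. Br2 (2.1 equiv) in AcOH at 20 °C should then fill C3 and C5 under the direction of the amine. In this variant the oxidation-prone aminophenol already has its position para to the hydroxyl blocked and meets only two equivalents of bromine. The route is rejoined at 7.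

Step 4 (removal of the amine). The ortho-hydroxy diazonium ion may lose its proton and rest as a neutral diazo oxide that resists reduction, or water may displace the bromine ortho to the diazonium group. The fallback sets out from 7 and caps the phenol first. MeI (1.05 equiv) with K2CO3 in acetone should alkylate the phenoxide in preference to the hindered, electron-poor amine and give 2,3,4-tribromo-5-(2,4-dibromophenoxy)-6-methoxyaniline F3. Aprotic reductive deamination with t-BuONO in DMF at 60 °C (the aryl radical takes hydrogen from the solvent) should give 1,2,3-tribromo-4-(2,4-dibromophenoxy)-5-methoxybenzene F4. BBr3 in CH2Cl2, −78 °C → rt, cleaves the methyl ether but not the diaryl ether. The route is rejoined at 9.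

Step 1 (nitration). The nitronium ion may attack C4 (para to the hydroxyl) in competition with C6, and over-nitration or oxidation of the phenol may lower the return further. The fallback sets out from 1 and places the nitrogen by directed metalation. MOMCl with i-Pr2NEt in CH2Cl2 should give 1-(methoxymethoxy)-2-phenoxybenzene F5. n-BuLi in THF at 0 °C should lithiate C6, the only carbon ortho to the acetal oxygens, and TsN3 at −78 °C should then give 1-azido-2-(methoxymethoxy)-3-phenoxybenzene F6. H2 over Pd/C in MeOH should reduce the azide to 2-(methoxymethoxy)-3-phenoxyaniline F7, and HCl in MeOH removes the acetal. The route is rejoined at 3, bypassing 2.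

**Further compounds**

F1 | step 3 | 4-bromo-2-(2,4-dibromophenoxy)-6-nitrophenol | O=[N+]([O-])c1cc(Br)cc(Oc2ccc(Br)cc2Br)c1O
F2 | step 3 | 2-amino-4-bromo-6-(2,4-dibromophenoxy)phenol | Nc1cc(Br)cc(Oc2ccc(Br)cc2Br)c1O
F3 | step 4 | 2,3,4-tribromo-5-(2,4-dibromophenoxy)-6-methoxyaniline | COc1c(N)c(Br)c(Br)c(Br)c1Oc1ccc(Br)cc1Br
F4 | step 4 | 1,2,3-tribromo-4-(2,4-dibromophenoxy)-5-methoxybenzene | COc1cc(Br)c(Br)c(Br)c1Oc1ccc(Br)cc1Br
F5 | step 1 | 1-(methoxymethoxy)-2-phenoxybenzene | COCOc1ccccc1Oc1ccccc1
F6 | step 1 | 1-azido-2-(methoxymethoxy)-3-phenoxybenzene | COCOc1c(N=[N+]=[N-])cccc1Oc1ccccc1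
F7 | step 1 | 2-(methoxymethoxy)-3-phenoxyaniline | COCOc1c(N)cccc1Oc1ccccc1
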